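**The balance.** Add up the columns of a reading and you come close to the charge: the last south reading adds up to 98.0%. So follow one rate, the loss of free starting material, and treat the rest as bookkeeping.

in all of them: starting material 0.44 M
- south: partner 0.49 M; protic impurity 8.8 mM; run made earlier
- north-west: partner 1 M; protic impurity 8.8 mM; run made earlier
- ochre: partner 0.660 M; protic impurity 8.80 mM; time 40 h
- amber: partner 1.30 M; protic impurity 8.80 mM; time 40 h

| run | time / h | intermediate A / % | target / % | intermediate B / % | side product / % | starting material / % |
|---|---|---|---|---|---|---|
| south | 2.00 | 5 | 1 | 0 | 1 | 92 |
| south | 5.00 | 13 | 0 | 0 | 3 | 88 |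
| south | 10.0 | 10 | 1 | 1 | 7 | 85 |
| south | 15.0 | 16 | 2 | 3 | 7 | 76 |
| south | 20.0 | 7 | 1 | 3 | 15 | 72 |
| north-west | 1.50 | 6 | 0 | 1 | 0 | 93 |
| north-west | 3.00 | 12 | 1 | 0 | 5 | 91 |
| north-west | 6.00 | 11 | 1 | 0 | 10 | 78 |
| north-west | 10.0 | 18 | 0 | 3 | 14 | 67 |
| north-west | 20.0 | 14 | 0 | 1 | 34 | 49 |

(standard deviation of a reading: 2 percentage points)

* which of these there is most of at the end, counted by the starting material in it, ochre (starting material / side product / intermediate A / intermediate B)
* which of these there is most of at the end, counted by the starting material in it, amber (starting material / side product / intermediate A / intermediate B)
* how much there is at the end of the one of these that leads, in percent of the starting material charged: ochre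
* how much there is at the end of the one of these that leads, in percent of the starting material charged: amber



**The rate.** North-west, richer in partner, keeps 49% of its starting material at 20.0 h, less than the 72% in south. So I take partner as the concentration that sets the order. Let a be the free fraction of starting material and p the free fraction of partner. The rate is then k times the partner charge times a times p. This isn't pseudo-first-order: p moves as well as a. I assume the protic impurity takes its share of partner at once, and that each starting material consumed costs two partners. Integrating to the last readings gives 0.0488 /M/h in south and 0.0497 /M/h in north-west. Their mean, 0.0492 /M/h, is the partner constant: the fractional loss of starting material per hour per molar of free partner.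

**Ochre's slowing.** Ochre starts at 0.0321 /h. By 40 h my reckoning puts ochre's a at 49.2% and its p at 30.9%, so its rate ends at 0.00495 /h. Taking intermediate A at its mean last reading, 10.5%, leaves ochre's side product, with intermediate B and target counted in, at 40.3%, and starting material leads.

**Amber.** For amber the same reckoning gives a = 20.3%, and side product, counted the same way, leads at 69.2%.

**The forecast.** It names starting material at 49% for ochre and side product at 63% for amber, holding that “nearly everything consumed ends up as side product”. I name the same leaders, but my amber figure is higher than the forecast's.

**The flasks.** Ochre ends with 55.5% starting material, amber with 66.2% side product. Ochre still has 46% of its partner free, more than my 30.9%. Put through the same integration, ochre's end gives 0.0361 /M/h, less than the partner constant of 0.0492 /M/h.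

    starting material + partner ⇌ intermediate A (K = 1.10 /M, k = 0.0524 /M/h)
    partner + intermediate A → side product (k = 0.168 /M/h)
    partner + intermediate A ⇌ intermediate B (K = 0.221 /M, k = 0.107 /M/h)
    intermediate B ⇌ intermediate C (K = 0.270, k = 0.00529 /h)
    intermediate C → target (k = 0.0367 /h)
    partner + protic impurity → quenched reagent (k = 13.6 /M/h)

**Second flask.** Take the flask like amber but with 0.52 M of partner. At 40 h the partner constant gives 58.3% starting material. The computed flask holds 64.2%.

The runs come from a simulation for substances that don't exist, noise included.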